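The cyclohexene ring of the acyl side chain (C1 bearing the aryl ketone, C5 the methyl, C6 the 1-hydroxyethyl group) is disconnected across C4–C5 and C1–C6. The plan exploits the 1,4-relation between the ketone carbon and the carbinol oxygen, read as a latent dihydrofuran. An enyne ether of (S,Z)-pent-3-en-2-ol is isomerised by base to an alkoxy vinylallene, whose intramolecular Diels–Alder reaction forms both bonds, the cis C5/C6 pair and, after hydrolysis, the C1=C2 alkene of a lactol. The lactol is then joined at C8 of a magnesiated 6-prenylcoumarin and oxidised to the ketone.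

Key step: step 5

Remarks on the chemistry:
- Atom labels: C0 is the ketone carbon, C1–C6 are the cyclohexene carbons (C1 bears C0, C5 the methyl, C6 the side chain) and C7 is the carbinol carbon. The coumarin is numbered as 2H-chromen-2-one.
- Lactol 10 is drawn ring-closed and is assumed to react through its hydroxy-aldehyde tautomer.
- Compounds 1, 4, 6, 11, 12 and 15 are taken as commercial (6 as its THF solution).

Step 1
Reactants: 1 pent-3-yn-2-one
Product: 2 (2S)-pent-3-yn-2-ol
Conditions: RuCl[(S,S)-TsDPEN](p-cymene) (1 mol %), iPrOH, rt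
Reagents that add atoms: none
Why: Noyori asymmetric transfer hydrogenation of an alkynyl ketone; the alkyne takes the place of the aryl group in the six-membered hydride-transfer transition state, so the (S,S)-catalyst should give the (S)-carbinol, which becomes C7.

Step 2
Reactants: 2 (2S)-pent-3-yn-2-ol
Product: 3 (2S,3Z)-pent-3-en-2-ol
Conditions: H2 (1 atm), Pd/CaCO3 poisoned with Pb(OAc)2 (Lindlar catalyst), quinoline, pentane, 0 °C
Reagents that add atoms: none
Why: Lindlar semihydrogenation adds H2 syn and should stop at the (Z)-alkene, which later fixes the cis relation of C5 and C6; the carbinol centre is not touched.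

Step 3
Reactants: 3 (2S,3Z)-pent-3-en-2-ol; 4 3-bromoprop-1-yne (propargyl bromide)
Product: 5 (2Z,4S)-4-(prop-2-yn-1-yloxy)pent-2-ene
Conditions: NaH, THF, 0 °C; then 4, Bu4NI (cat.), 0 °C → rt
Reagents that add atoms: none
Why: Williamson ether synthesis at the primary propargylic bromide; the C–O bond of the stereocentre is not broken.

Step 4
Reactants: 5 (2Z,4S)-4-(prop-2-yn-1-yloxy)pent-2-ene; 6 bromoethene (vinyl bromide)
Product: 7 (2Z,4S)-4-(pent-4-en-2-yn-1-yloxy)pent-2-ene
Conditions: Pd(PPh3)4 (3 mol %), CuI (5 mol %), Et2NH, THF, rt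
Reagents that add atoms: none
Why: Sonogashira coupling of the terminal alkyne with a vinyl halide should give the conjugated enyne without touching the (Z)-alkene or the allylic ether.

Step 5
Reactants: 7 (2Z,4S)-4-(pent-4-en-2-yn-1-yloxy)pent-2-ene
Product: 10 (1S,7R,7aR)-1,7-dimethyl-1,3,5,6,7,7a-hexahydro-2-benzofuran-3-ol (lactol; C3 epimers), via vinylallene ether 8 (not isolated), via dienol ether 9 (not isolated)
Conditions: KOtBu (0.3 equiv), t-BuOH/THF (0.02 M), BHT, 25 → 75 °C; then 0.5 M aq. HCl, THF, 0 °C → rt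
Reagents that add atoms: water (O)
Why: tert-Butoxide removes a proton from the O–CH2 group and the anion is reprotonated at the distal alkyne carbon, giving the 1-alkoxypenta-1,2,4-triene 8 (the known propargyl ether to allenyl ether isomerisation). The s-cis vinylallene then adds through its central allene carbon (C1) and its vinyl CH2 (C4) to the tethered (Z)-alkene in a thermal suprafacial [4+2] cycloaddition; the closest known reaction type is the intramolecular Diels–Alder reaction of vinylallenes that carry the dienophile on the allene terminus, here run as an isomerisation/cycloaddition cascade of a propargyl ether. The six-membered ring closes by the concerted cycloaddition itself (C1–C6 and C4–C5), and the five-membered oxacycle is the fused tether ring O–C7–C6–C1=C0, in which the remaining allene double bond becomes a cyclic enol ether conjugated with the new C2=C3 bond. C5 and C6 should come out cis because both carbons of the (Z)-alkene are attacked from one face, and C7 sets their absolute sense: A(1,3) strain with the (Z)-methyl holds the carbinol hydrogen in the alkene plane, so the diene, delivered by the oxygen, adds to the face syn to oxygen and anti to the C7 methyl, which corresponds to (5R,6R) from the (S)-ether. The cycloaddition must outrun [2,3]-Wittig and [3,3]-Claisen shifts of the allyl ether and further isomerisation of the triene; catalytic alkoxide in a protic medium keeps the carbanion short-lived, the vinylallene is a strained and reactive diene, and its vinyl terminus carries no alkyl group for a 1,5-hydrogen shift. Acid then protonates the dienol ether at its terminus C3 and water adds at C0, so lactol 10 should already carry the C1=C2 alkene of the target enone.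

Step 6
Reactants: 11 benzene-1,3,5-triol (phloroglucinol); 12 ethyl 2-methyl-3-oxobutanoate
Product: 13 5,7-dihydroxy-3,4-dimethyl-2H-chromen-2-one
Conditions: MeSO3H, 0 °C → rt
Reagents that add atoms: none
Why: Pechmann condensation; the triol is threefold symmetric, so only one coumarin can form.

Step 7
Reactants: 13 5,7-dihydroxy-3,4-dimethyl-2H-chromen-2-one
Product: 14 5-hydroxy-7-(methoxymethoxy)-3,4-dimethyl-2H-chromen-2-one
Conditions: MOMCl (1.05 equiv), K2CO3 (1.1 equiv), acetone, 0 °C → rt
Reagents that add atoms: chloromethyl methyl ether (COCCl)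
Why: Williamson-type O-alkylation; the 7-OH is the more acidic and unhindered hydroxyl, whereas the 5-OH is peri to the 4-methyl group, so one equivalent should react at O7.

Step 8
Reactants: 14 5-hydroxy-7-(methoxymethoxy)-3,4-dimethyl-2H-chromen-2-one; 15 3-chloro-3-methylbut-1-yne
Product: 16 7-(methoxymethoxy)-3,4-dimethyl-5-[(2-methylbut-3-yn-2-yl)oxy]-2H-chromen-2-one
Conditions: K2CO3, KI, CuI (5 mol %), DMF, 60 °C
Reagents that add atoms: none
Why: Copper-catalysed propargylic substitution of the tertiary chloride by the phenoxide, a method that tolerates hindered phenols; 60 °C is below the onset of the propargyl Claisen rearrangement.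

Step 9
Reactants: 16 7-(methoxymethoxy)-3,4-dimethyl-5-[(2-methylbut-3-yn-2-yl)oxy]-2H-chromen-2-one
Product: 17 8-iodo-7-(methoxymethoxy)-3,4-dimethyl-5-[(2-methylbut-3-yn-2-yl)oxy]-2H-chromen-2-one
Conditions: NIS (1.05 equiv), CF3CO2H (10 mol %), MeCN, 0 °C
Reagents that add atoms: N-iodosuccinimide (O=C1CCC(=O)N1I)
Why: Electrophilic aromatic iodination; C8 is para to O5, ortho to O7 and flanked only by the ring oxygen, whereas C6 lies under the tertiary ether that the 4-methyl group pushes toward it, so iodine should enter at C8.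

Step 10
Reactants: 17 8-iodo-7-(methoxymethoxy)-3,4-dimethyl-5-[(2-methylbut-3-yn-2-yl)oxy]-2H-chromen-2-one
Product: 18 8-iodo-7-(methoxymethoxy)-3,4-dimethyl-5-[(2-methylbut-3-en-2-yl)oxy]-2H-chromen-2-one
Conditions: H2 (1 atm, 1 equiv uptake), Pd/CaCO3 poisoned with Pb(OAc)2 (Lindlar catalyst), quinoline, EtOAc, rt
Reagents that add atoms: none
Why: Lindlar semihydrogenation of the terminal alkyne; the poisoned catalyst should leave the aryl–iodine bond intact if the reaction is stopped after one equivalent of H2.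

Step 11
Reactants: 18 8-iodo-7-(methoxymethoxy)-3,4-dimethyl-5-[(2-methylbut-3-en-2-yl)oxy]-2H-chromen-2-one
Product: 19 5-hydroxy-8-iodo-7-(methoxymethoxy)-3,4-dimethyl-6-(3-methylbut-2-en-1-yl)-2H-chromen-2-one
Conditions: PhNEt2, 130 °C
Reagents that add atoms: none
Why: Aromatic Claisen rearrangement ([3,3]-sigmatropic); C6 is the only hydrogen-bearing ortho carbon of O5 (the other is the ring-fusion carbon C4a), and the allyl inversion turns the 1,1-dimethylallyl ether into the 3-methylbut-2-enyl group.

Step 12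
Reactants: 19 5-hydroxy-8-iodo-7-(methoxymethoxy)-3,4-dimethyl-6-(3-methylbut-2-en-1-yl)-2H-chromen-2-one
Product: 20 8-iodo-5-methoxy-7-(methoxymethoxy)-3,4-dimethyl-6-(3-methylbut-2-en-1-yl)-2H-chromen-2-one
Conditions: MeI, K2CO3, DMF, 40 °C
Reagents that add atoms: iodomethane (CI)
Why: Williamson methylation of the only free phenol.

Step 13
Reactants: 20 8-iodo-5-methoxy-7-(methoxymethoxy)-3,4-dimethyl-6-(3-methylbut-2-en-1-yl)-2H-chromen-2-one; 10 (1S,7R,7aR)-1,7-dimethyl-1,3,5,6,7,7a-hexahydro-2-benzofuran-3-ol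
Product: 23 8-{hydroxy[(5R,6R)-6-[(1S)-1-hydroxyethyl]-5-methylcyclohex-1-en-1-yl]methyl}-5-methoxy-7-(methoxymethoxy)-3,4-dimethyl-6-(3-methylbut-2-en-1-yl)-2H-chromen-2-one (carbinol epimers), via arylmagnesium chloride 21 (not isolated), via chloromagnesium lactolate 22 (not isolated)
Conditions: 20, iPrMgCl·LiCl (1.05 equiv), THF, −40 °C; separately 10, MeMgCl (1.0 equiv), THF, −40 °C; combine, LaCl3·2LiCl (1 equiv), −40 → 0 °C; aq. NH4Cl
Reagents that add atoms: none
Why: Iodine–magnesium exchange gives an aryl Grignard reagent stabilised by its two flanking oxygens, which at low temperature should spare the lactone and add 1,2 to the aldehyde tautomer of the lactolate (Grignard addition); the new carbinol centre forms without control and is erased in step 14.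

Step 14
Reactants: 23 8-{hydroxy[(5R,6R)-6-[(1S)-1-hydroxyethyl]-5-methylcyclohex-1-en-1-yl]methyl}-5-methoxy-7-(methoxymethoxy)-3,4-dimethyl-6-(3-methylbut-2-en-1-yl)-2H-chromen-2-one
Product: 24 8-{[(5R,6R)-6-[(1S)-1-hydroxyethyl]-5-methylcyclohex-1-en-1-yl]carbonyl}-5-methoxy-7-(methoxymethoxy)-3,4-dimethyl-6-(3-methylbut-2-en-1-yl)-2H-chromen-2-one
Conditions: MnO2 (activated, 20 equiv), CH2Cl2, rt
Reagents that add atoms: none
Why: MnO2 oxidation is selective for the doubly activated benzylic and allylic alcohol, so the saturated secondary carbinol at C7 should remain.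

Step 15
Reactants: 24 8-{[(5R,6R)-6-[(1S)-1-hydroxyethyl]-5-methylcyclohex-1-en-1-yl]carbonyl}-5-methoxy-7-(methoxymethoxy)-3,4-dimethyl-6-(3-methylbut-2-en-1-yl)-2H-chromen-2-one
Product: 25 7-hydroxy-8-{[(5R,6R)-6-[(1S)-1-hydroxyethyl]-5-methylcyclohex-1-en-1-yl]carbonyl}-5-methoxy-3,4-dimethyl-6-(3-methylbut-2-en-1-yl)-2H-chromen-2-one (CNP0197455.1)
Conditions: 2 M aq. HCl, MeOH, rt
Reagents that add atoms: none
Why: Acid hydrolysis of the aryl methoxymethyl acetal, which is activated by the ortho ketone, should proceed under conditions too mild to cyclise the prenyl phenol or epimerise C5–C7.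

Compound list
1 | pent-3-yn-2-one | CC#CC(C)=O | starting material
2 | (2S)-pent-3-yn-2-ol | C[C@H](O)C#CC | intermediate
3 | (2S,3Z)-pent-3-en-2-ol | C[C@H](O)/C=C\C | intermediate
4 | 3-bromoprop-1-yne (propargyl bromide) | C#CCBr | starting material
5 | (2Z,4S)-4-(prop-2-yn-1-yloxy)pent-2-ene | C[C@H](OCC#C)/C=C\C | intermediate
6 | bromoethene (vinyl bromide) | C=CBr | starting material
7 | (2Z,4S)-4-(pent-4-en-2-yn-1-yloxy)pent-2-ene | C[C@H](OCC#CC=C)/C=C\C | intermediate
8 | (2Z,4S)-4-(penta-1,2,4-trien-1-yloxy)pent-2-ene (vinylallene ether; both allene senses) | C[C@H](OC=C=CC=C)/C=C\C | intermediate (not isolated)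
9 | (1S,7R,7aR)-1,7-dimethyl-1,6,7,7a-tetrahydro-2-benzofuran (dienol ether) | C1=C2C=CC[C@@H](C)[C@H]2[C@H](C)O1 | intermediate (not isolated)
10 | (1S,7R,7aR)-1,7-dimethyl-1,3,5,6,7,7a-hexahydro-2-benzofuran-3-ol (C3 epimers) | OC1C2=CCC[C@@H](C)[C@H]2[C@H](C)O1 | intermediate
11 | benzene-1,3,5-triol (phloroglucinol) | Oc1cc(O)cc(O)c1 | starting material
12 | ethyl 2-methyl-3-oxobutanoate | CCOC(=O)C(C)C(C)=O | starting material
13 | 5,7-dihydroxy-3,4-dimethyl-2H-chromen-2-one | Cc1c(C)c2c(O)cc(O)cc2oc1=O | intermediate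
14 | 5-hydroxy-7-(methoxymethoxy)-3,4-dimethyl-2H-chromen-2-one | Cc1c(C)c2c(O)cc(OCOC)cc2oc1=O | intermediate
15 | 3-chloro-3-methylbut-1-yne | CC(C)(Cl)C#C | starting material
16 | 7-(methoxymethoxy)-3,4-dimethyl-5-[(2-methylbut-3-yn-2-yl)oxy]-2H-chromen-2-one | Cc1c(C)c2c(OC(C)(C)C#C)cc(OCOC)cc2oc1=O | intermediate
17 | 8-iodo-7-(methoxymethoxy)-3,4-dimethyl-5-[(2-methylbut-3-yn-2-yl)oxy]-2H-chromen-2-one | Cc1c(C)c2c(OC(C)(C)C#C)cc(OCOC)c(I)c2oc1=O | intermediate
18 | 8-iodo-7-(methoxymethoxy)-3,4-dimethyl-5-[(2-methylbut-3-en-2-yl)oxy]-2H-chromen-2-one | Cc1c(C)c2c(OC(C)(C)C=C)cc(OCOC)c(I)c2oc1=O | intermediate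
19 | 5-hydroxy-8-iodo-7-(methoxymethoxy)-3,4-dimethyl-6-(3-methylbut-2-en-1-yl)-2H-chromen-2-one | Cc1c(C)c2c(O)c(CC=C(C)C)c(OCOC)c(I)c2oc1=O | intermediate
20 | 8-iodo-5-methoxy-7-(methoxymethoxy)-3,4-dimethyl-6-(3-methylbut-2-en-1-yl)-2H-chromen-2-one | COc1c(CC=C(C)C)c(OCOC)c(I)c2oc(=O)c(C)c(C)c12 | intermediate
21 | [5-methoxy-7-(methoxymethoxy)-3,4-dimethyl-6-(3-methylbut-2-en-1-yl)-2-oxo-2H-chromen-8-yl]magnesium chloride | COc1c(CC=C(C)C)c(OCOC)c([Mg]Cl)c2oc(=O)c(C)c(C)c12 | intermediate (not isolated)
22 | chloromagnesium salt of lactol 10 (in equilibrium with the open aldehyde alkoxide) | Cl[Mg]OC1C2=CCC[C@@H](C)[C@H]2[C@H](C)O1 | intermediate (not isolated)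
23 | 8-{hydroxy[(5R,6R)-6-[(1S)-1-hydroxyethyl]-5-methylcyclohex-1-en-1-yl]methyl}-5-methoxy-7-(methoxymethoxy)-3,4-dimethyl-6-(3-methylbut-2-en-1-yl)-2H-chromen-2-one (carbinol epimers) | COc1c(CC=C(C)C)c(OCOC)c(C(O)C2=CCC[C@@H](C)[C@H]2[C@H](C)O)c2oc(=O)c(C)c(C)c12 | intermediate
24 | 8-{[(5R,6R)-6-[(1S)-1-hydroxyethyl]-5-methylcyclohex-1-en-1-yl]carbonyl}-5-methoxy-7-(methoxymethoxy)-3,4-dimethyl-6-(3-methylbut-2-en-1-yl)-2H-chromen-2-one | COc1c(CC=C(C)C)c(OCOC)c(C(=O)C2=CCC[C@@H](C)[C@H]2[C@H](C)O)c2oc(=O)c(C)c(C)c12 | intermediate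
25 | 7-hydroxy-8-{[(5R,6R)-6-[(1S)-1-hydroxyethyl]-5-methylcyclohex-1-en-1-yl]carbonyl}-5-methoxy-3,4-dimethyl-6-(3-methylbut-2-en-1-yl)-2H-chromen-2-one | COc1c(CC=C(C)C)c(O)c(C(=O)C2=CCC[C@@H](C)[C@H]2[C@H](C)O)c2oc(=O)c(C)c(C)c12 | target

Total step count: 15. Longest linear sequence: 10 steps (steps 6 to 15, from 11 and 12 to 25); the side-chain branch is 5 steps (steps 1 to 5).

Steps most likely to fail

Step 5. The allenyl ether may be diverted before it cyclises, by [3,3] rearrangement of the allyl allenyl ether, by further base-induced isomerisation of the triene or by polymerisation, or the cycloaddition may be too slow at temperatures the allene tolerates. The fallback sets out from 3 and comes back at 10, and replaces the ether tether by an ester tether. Alcohol 3 is esterified with commercial (2E)-penta-2,4-dienoic acid (DCC, DMAP, CH2Cl2) to give (2S,3Z)-pent-3-en-2-yl (2E)-penta-2,4-dienoate F1. A thermal intramolecular Diels–Alder reaction (o-dichlorobenzene, BHT, about 200 °C) should then give, under the same A(1,3) control, (3S,3aR,4R)-3,4-dimethyl-3a,4,5,7a-tetrahydro-2-benzofuran-1(3H)-one F2. DBU should move the alkene into conjugation to give (3S,3aR,4R)-3,4-dimethyl-3a,4,5,6-tetrahydro-2-benzofuran-1(3H)-one F3, and iBu2AlH at −78 °C should reduce F3 to lactol 10.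

Step 13. The organomagnesium species may be consumed by addition to the coumarin lactone or by deprotonation of its 4-methyl group before the masked aldehyde reacts, or the exchange at the crowded, electron-rich iodide may be slow. The fallback sets out from 20 and 10 and comes back at 23, and replaces the preformed Grignard reagent by a Nozaki–Hiyama–Kishi coupling (CrCl2 in excess, NiCl2 cat., DMF, rt). The organochromium species formed in the flask, [5-methoxy-7-(methoxymethoxy)-3,4-dimethyl-6-(3-methylbut-2-en-1-yl)-2-oxo-2H-chromen-8-yl]chromium dichloride F4, adds to aldehydes but not to lactones and tolerates the free hydroxyl of the lactol.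

Step 10. The C8 iodine may be lost by hydrogenolysis on the palladium surface, or the alkene may be over-reduced. The fallback sets out from 14 and comes back at 18, and installs the allyl ether directly so that no hydrogenation is run on an aryl iodide. 2-Methylbut-3-en-2-ol is converted (n-BuLi, then ClCO2Me, THF) into methyl 2-methylbut-3-en-2-yl carbonate F5. Tsuji–Trost O-allylation of 14 with F5 (Pd(PPh3)4, THF, 0 °C) should give the branched ether 7-(methoxymethoxy)-3,4-dimethyl-5-[(2-methylbut-3-en-2-yl)oxy]-2H-chromen-2-one F6. Acid-free iodination of F6 (NIS, MeCN, 0 °C) should then give 18.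

Further compounds
F1 | step 5 | (2S,3Z)-pent-3-en-2-yl (2E)-penta-2,4-dienoate | C[C@H](OC(=O)/C=C/C=C)/C=C\C
F2 | step 5 | (3S,3aR,4R)-3,4-dimethyl-3a,4,5,7a-tetrahydro-2-benzofuran-1(3H)-one (C7a epimers) | O=C1C2C=CC[C@@H](C)[C@H]2[C@H](C)O1
F3 | step 5 | (3S,3aR,4R)-3,4-dimethyl-3a,4,5,6-tetrahydro-2-benzofuran-1(3H)-one | O=C1C2=CCC[C@@H](C)[C@H]2[C@H](C)O1
F4 | step 13 | [5-methoxy-7-(methoxymethoxy)-3,4-dimethyl-6-(3-methylbut-2-en-1-yl)-2-oxo-2H-chromen-8-yl]chromium dichloride | COc1c(CC=C(C)C)c(OCOC)c([Cr](Cl)Cl)c2oc(=O)c(C)c(C)c12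
F5 | step 10 | methyl 2-methylbut-3-en-2-yl carbonate | COC(=O)OC(C)(C)C=C
F6 | step 10 | 7-(methoxymethoxy)-3,4-dimethyl-5-[(2-methylbut-3-en-2-yl)oxy]-2H-chromen-2-one | Cc1c(C)c2c(OC(C)(C)C=C)cc(OCOC)cc2oc1=O
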